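**Retrosynthetic overview**

1. Target 26 comes from its bis-silyl ether 25 by buffered fluoride. The benzofuran oxygen O1 and the 4'-oxygen are masked as MOM ethers until just before the key step; O7 and O3' stay silylated to the end.
2. 25 comes from the open-chain (S)-2,3-diarylpropanoate 23 by forming O1–C2. C2 is the benzylic carbon para to the 4'-OH of the catechol ring (ring B), so two-electron oxidation of that 4-hydroxybenzyl unit makes C2 the methide carbon of a p-quinone methide. The C7a–OH phenol of ring A adds to it and closes the dihydrofuran ring, the only ring made in the route.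
3. 23 comes from aryl bromide 20 by Heck coupling at C5 and MOM removal. The C2–C3 bond and the C3 stereocentre come from Evans benzylation of arylacetyl imide 11 with benzyl bromide 16.
4. 11 comes from 5-bromo-2-hydroxy-3-methoxybenzaldehyde (demethylation, ordered protection, one-carbon homologation). 16 comes from 3,4-dihydroxybenzaldehyde.

Key step: step 17

Remark: the spectator oxygens (future O7 and O3') are carried as triisopropylsilyl (TIPS) ethers rather than smaller silyl ethers, because TIPS does not migrate between catechol oxygens under amine bases and tolerates LiOOH.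

**Route**

Step 1
Reactants: 1 5-bromo-2-hydroxy-3-methoxybenzaldehyde
Product: 2 5-bromo-2,3-dihydroxybenzaldehyde
Conditions: BBr3, CH2Cl2, −78 °C to rt; H2O
Reagents that add atoms: none
Why: Lewis-acid-assisted demethylation of the aryl methyl ether by BBr3, with the aldehyde and aryl bromide inert, should free the catechol before any sensitive group is present.

Step 2
Reactants: 2 5-bromo-2,3-dihydroxybenzaldehyde
Product: 3 5-bromo-2-hydroxy-3-(triisopropylsilyloxy)benzaldehyde
Conditions: TIPSCl (1.05 equiv), imidazole, DMF, 0 °C to rt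
Reagents that add atoms: triisopropylsilyl chloride, CC(C)[Si](Cl)(C(C)C)C(C)C
Why: Imidazole-mediated silylation should go to the 3-OH because the 2-OH is flanked on both sides and hydrogen-bonded to the formyl group, and any O-to-O silyl shift also ends at O3 since the anion prefers the formyl-conjugated O2.

Step 3
Reactants: 3 5-bromo-2-hydroxy-3-(triisopropylsilyloxy)benzaldehyde
Product: 4 5-bromo-2-(methoxymethoxy)-3-(triisopropylsilyloxy)benzaldehyde
Conditions: MOMCl, i-Pr2NEt, CH2Cl2, 0 °C to rt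
Reagents that add atoms: chloromethyl methyl ether, COCCl
Why: O-alkylation of the remaining salicylaldehyde phenol with MOMCl under a weak amine base should mask the future O1 without moving the bulky silyl group.

Step 4
Reactants: 4 5-bromo-2-(methoxymethoxy)-3-(triisopropylsilyloxy)benzaldehyde
Product: 5 5-bromo-1-ethenyl-2-(methoxymethoxy)-3-(triisopropylsilyloxy)benzene
Conditions: Ph3PCH3Br, KOtBu, THF, 0 °C to rt
Reagents that add atoms: methyltriphenylphosphonium bromide, C[P+](c1ccccc1)(c1ccccc1)c1ccccc1.[Br-]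
Why: Wittig methylenation of an aromatic aldehyde with the non-stabilised ylide is general and leaves the aryl bromide, MOM and silyl ethers alone.

Step 5
Reactants: 5 5-bromo-1-ethenyl-2-(methoxymethoxy)-3-(triisopropylsilyloxy)benzene
Product: 7 2-[5-bromo-2-(methoxymethoxy)-3-(triisopropylsilyloxy)phenyl]ethan-1-ol, via alkylborane 6 (not isolated)
Conditions: 9-BBN, THF, 0 °C to rt; then 30% H2O2, 3 M aq NaOAc, 0 °C to rt
Reagents that add atoms: hydrogen peroxide, OO
Why: Hydroboration of the styrene with 9-BBN is anti-Markovnikov, and the acetate-buffered peroxide oxidation of the C–B bond should spare the aryl silyl ether.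

Step 6
Reactants: 7 2-[5-bromo-2-(methoxymethoxy)-3-(triisopropylsilyloxy)phenyl]ethan-1-ol
Product: 8 [5-bromo-2-(methoxymethoxy)-3-(triisopropylsilyloxy)phenyl]acetic acid
Conditions: TEMPO (cat.), PhI(OAc)2, MeCN/H2O 1:1, rt
Reagents that add atoms: water, O
Why: The oxoammonium (TEMPO/PhI(OAc)2) oxidation in aqueous acetonitrile takes the primary alcohol through the aldehyde hydrate to the acid under near-neutral conditions that MOM, TIPS and ArBr tolerate.

Step 7
Reactants: 8 [5-bromo-2-(methoxymethoxy)-3-(triisopropylsilyloxy)phenyl]acetic acid; 9 (S)-4-benzyloxazolidin-2-one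
Product: 11 (S)-4-benzyl-3-{[5-bromo-2-(methoxymethoxy)-3-(triisopropylsilyloxy)phenyl]acetyl}oxazolidin-2-one, via mixed pivalic anhydride 10 (not isolated)
Conditions: PivCl, Et3N, THF, −20 °C; then 9, LiCl, −20 °C to rt
Reagents that add atoms: none
Why: Mixed-anhydride activation followed by LiCl-promoted N-acylation of the oxazolidinone is a standard way to attach the Evans auxiliary to arylacetic acids.

Step 8
Reactants: 12 3,4-dihydroxybenzaldehyde
Product: 13 3-hydroxy-4-(methoxymethoxy)benzaldehyde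
Conditions: MOMCl (1.05 equiv), K2CO3 (1.1 equiv), acetone, 0 °C to rt
Reagents that add atoms: chloromethyl methyl ether, COCCl
Why: The 4-OH, para to the formyl group, is the more acidic phenol, so mono-deprotonation and O-alkylation should place MOM on the future O4'.

Step 9
Reactants: 13 3-hydroxy-4-(methoxymethoxy)benzaldehyde
Product: 14 4-(methoxymethoxy)-3-(triisopropylsilyloxy)benzaldehyde
Conditions: TIPSCl, imidazole, DMF, rt
Reagents that add atoms: triisopropylsilyl chloride, CC(C)[Si](Cl)(C(C)C)C(C)C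
Why: Silylation of the single remaining phenol is unambiguous.

Step 10
Reactants: 14 4-(methoxymethoxy)-3-(triisopropylsilyloxy)benzaldehyde
Product: 15 [4-(methoxymethoxy)-3-(triisopropylsilyloxy)phenyl]methanol
Conditions: NaBH4, MeOH, 0 °C
Reagents that add atoms: none
Why: Borohydride reduction of the aldehyde is chemoselective and brief enough at 0 °C to leave the aryl silyl ether intact.

Step 11
Reactants: 15 [4-(methoxymethoxy)-3-(triisopropylsilyloxy)phenyl]methanol
Product: 16 4-(bromomethyl)-1-(methoxymethoxy)-2-(triisopropylsilyloxy)benzene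
Conditions: CBr4, PPh3, CH2Cl2, 0 °C; used at once
Reagents that add atoms: carbon tetrabromide, BrC(Br)(Br)Br
Why: The Appel reaction converts the benzylic alcohol into the bromide under neutral conditions compatible with the acetal and the silyl ether.

Step 12
Reactants: 11 (S)-4-benzyl-3-{[5-bromo-2-(methoxymethoxy)-3-(triisopropylsilyloxy)phenyl]acetyl}oxazolidin-2-one; 16 4-(bromomethyl)-1-(methoxymethoxy)-2-(triisopropylsilyloxy)benzene
Product: 18 (S)-4-benzyl-3-{(2S)-2-[5-bromo-2-(methoxymethoxy)-3-(triisopropylsilyloxy)phenyl]-3-[4-(methoxymethoxy)-3-(triisopropylsilyloxy)phenyl]propanoyl}oxazolidin-2-one, via sodium Z-enolate 17 (not isolated)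
Conditions: NaHMDS, THF, −78 °C; then 16 (1.5 equiv), −78 to −40 °C
Reagents that add atoms: none
Why: In this Evans asymmetric alkylation the chelated Z-enolate is shielded on one face by the C4 benzyl group of the (S)-auxiliary, so the benzyl bromide should add to the open face and set the (S) centre that becomes C3.

Step 13
Reactants: 18 (S)-4-benzyl-3-{(2S)-2-[5-bromo-2-(methoxymethoxy)-3-(triisopropylsilyloxy)phenyl]-3-[4-(methoxymethoxy)-3-(triisopropylsilyloxy)phenyl]propanoyl}oxazolidin-2-one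
Product: 19 (2S)-2-[5-bromo-2-(methoxymethoxy)-3-(triisopropylsilyloxy)phenyl]-3-[4-(methoxymethoxy)-3-(triisopropylsilyloxy)phenyl]propanoic acid
Conditions: LiOH, 30% H2O2, THF/H2O 3:1, 0 °C; Na2SO3; 1 M HCl to pH 3
Reagents that add atoms: hydrogen peroxide, OO
Why: Lithium hydroperoxide attacks the exocyclic carbonyl of hindered N-acyloxazolidinones selectively and is too weakly basic to epimerise the α-aryl centre, and the auxiliary is recovered.

Step 14
Reactants: 19 (2S)-2-[5-bromo-2-(methoxymethoxy)-3-(triisopropylsilyloxy)phenyl]-3-[4-(methoxymethoxy)-3-(triisopropylsilyloxy)phenyl]propanoic acid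
Product: 20 methyl (2S)-2-[5-bromo-2-(methoxymethoxy)-3-(triisopropylsilyloxy)phenyl]-3-[4-(methoxymethoxy)-3-(triisopropylsilyloxy)phenyl]propanoate
Conditions: TMSCHN2, toluene/MeOH 4:1, 0 °C to rt
Reagents that add atoms: trimethylsilyldiazomethane, C[Si](C)(C)C=[N+]=[N-]
Why: Esterification with TMSCHN2 proceeds without base, so the enolisable α-aryl centre keeps its configuration.

Step 15
Reactants: 20 methyl (2S)-2-[5-bromo-2-(methoxymethoxy)-3-(triisopropylsilyloxy)phenyl]-3-[4-(methoxymethoxy)-3-(triisopropylsilyloxy)phenyl]propanoate; 21 methyl acrylate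
Product: 22 methyl (2S)-2-{5-[(E)-3-methoxy-3-oxoprop-1-enyl]-2-(methoxymethoxy)-3-(triisopropylsilyloxy)phenyl}-3-[4-(methoxymethoxy)-3-(triisopropylsilyloxy)phenyl]propanoate
Conditions: Pd2(dba)3 (cat.), [t-Bu3PH]BF4 (cat.), Cy2NMe, dioxane, rt to 40 °C
Reagents that add atoms: none
Why: Heck–Mizoroki coupling of the unhindered aryl bromide with an acrylate gives the E-cinnamate by syn-insertion and syn-β-hydride elimination, and the bulky trialkylphosphine allows a temperature at which the amine base should not touch the α-aryl ester.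

Step 16
Reactants: 22 methyl (2S)-2-{5-[(E)-3-methoxy-3-oxoprop-1-enyl]-2-(methoxymethoxy)-3-(triisopropylsilyloxy)phenyl}-3-[4-(methoxymethoxy)-3-(triisopropylsilyloxy)phenyl]propanoate
Product: 23 methyl (2S)-2-{2-hydroxy-5-[(E)-3-methoxy-3-oxoprop-1-enyl]-3-(triisopropylsilyloxy)phenyl}-3-[4-hydroxy-3-(triisopropylsilyloxy)phenyl]propanoate
Conditions: HCl (3 M in MeOH), rt; NaHCO3 before concentration; used directly
Reagents that add atoms: none
Why: Acid-catalysed acetal exchange releases both MOM groups as dimethoxymethane, aryl TIPS ethers tolerate methanolic HCl, and methanol as solvent should hold the A-ring hydroxy ester open rather than let it lactonise.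

Step 17
Reactants: 23 methyl (2S)-2-{2-hydroxy-5-[(E)-3-methoxy-3-oxoprop-1-enyl]-3-(triisopropylsilyloxy)phenyl}-3-[4-hydroxy-3-(triisopropylsilyloxy)phenyl]propanoate
Product: 25 methyl (2R,3R)-2-[4-hydroxy-3-(triisopropylsilyloxy)phenyl]-5-[(E)-3-methoxy-3-oxoprop-1-enyl]-7-(triisopropylsilyloxy)-2,3-dihydro-1-benzofuran-3-carboxylate, via p-quinone methide 24 (not isolated)
Conditions: DDQ (1.05 equiv), CH2Cl2, 0 °C, Ar; filter, aq NaHCO3
Reagents that add atoms: none
Why: DDQ takes a hydride equivalent from the 4-hydroxybenzyl unit of ring B to give p-quinone methide 24, whose methide carbon is C2, and the C7a–OH phenol of ring A adds to it in a 1,6-addition that re-aromatises ring B and forms O1–C2. The closest known reaction types are the DDQ dehydrogenative cyclisation of 2'-hydroxyisoflavans to pterocarpans and the DDQ oxidation of 4-alkylguaiacols to quinone methides that are captured by an internal hydroxyl group. The dihydrofuran ring closes in the 5-exo-trig mode. C3 is not touched because its C–H bond takes no part, and the new C2 centre is controlled by the C3 ester: the phenol should add to the methide face that places the aryl group trans to CO2Me, and reversible ring opening under the acidic hydroquinone by-product should funnel any cis isomer and both methide geometries to the trans-(2R,3R) product. The step needs oxidation of the ring-B phenol in preference to the ring-A phenol; ring A has no benzylic hydrogen para to its OH (that carbon carries the acrylate) and its only benzylic C–H is tertiary, ortho and α to an ester, and a hydride-abstracting quinone is used because a one-electron oxidant such as Ag2O would turn the 4-hydroxycinnamate ring into a phenoxyl radical and couple it. One equivalent at 0 °C should let the intramolecular capture outrun tautomerisation of 24 to the stilbene and leave the product, which needs forcing conditions for dehydrogenation to the benzofuran, intact.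

Step 18
Reactants: 25 methyl (2R,3R)-2-[4-hydroxy-3-(triisopropylsilyloxy)phenyl]-5-[(E)-3-methoxy-3-oxoprop-1-enyl]-7-(triisopropylsilyloxy)-2,3-dihydro-1-benzofuran-3-carboxylate
Product: 26 methyl (2R,3R)-2-(3,4-dihydroxyphenyl)-7-hydroxy-5-[(E)-3-methoxy-3-oxoprop-1-enyl]-2,3-dihydro-1-benzofuran-3-carboxylate
Conditions: TBAF, AcOH (1:1, 2.5 equiv), THF, 0 °C to rt
Reagents that add atoms: none
Why: Fluoride cleaves aryl silyl ethers readily, and the acetic acid buffer keeps the phenols protonated, which should prevent base-induced ring opening, epimerisation and catechol oxidation.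

**Compound list**

1 | 5-bromo-2-hydroxy-3-methoxybenzaldehyde | COc1cc(Br)cc(C=O)c1O | starting material
2 | 5-bromo-2,3-dihydroxybenzaldehyde | Oc1cc(Br)cc(C=O)c1O | intermediate
3 | 5-bromo-2-hydroxy-3-(triisopropylsilyloxy)benzaldehyde | CC(C)[Si](Oc1cc(Br)cc(C=O)c1O)(C(C)C)C(C)C | intermediate
4 | 5-bromo-2-(methoxymethoxy)-3-(triisopropylsilyloxy)benzaldehyde | COCOc1c(C=O)cc(Br)cc1O[Si](C(C)C)(C(C)C)C(C)C | intermediate
5 | 5-bromo-1-ethenyl-2-(methoxymethoxy)-3-(triisopropylsilyloxy)benzene | COCOc1c(C=C)cc(Br)cc1O[Si](C(C)C)(C(C)C)C(C)C | intermediate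
6 | 9-{2-[5-bromo-2-(methoxymethoxy)-3-(triisopropylsilyloxy)phenyl]ethyl}-9-borabicyclo[3.3.1]nonane | COCOc1c(CCB2C3CCCC2CCC3)cc(Br)cc1O[Si](C(C)C)(C(C)C)C(C)C | intermediate (not isolated)
7 | 2-[5-bromo-2-(methoxymethoxy)-3-(triisopropylsilyloxy)phenyl]ethan-1-ol | COCOc1c(CCO)cc(Br)cc1O[Si](C(C)C)(C(C)C)C(C)C | intermediate
8 | [5-bromo-2-(methoxymethoxy)-3-(triisopropylsilyloxy)phenyl]acetic acid | COCOc1c(CC(=O)O)cc(Br)cc1O[Si](C(C)C)(C(C)C)C(C)C | intermediate
9 | (S)-4-benzyloxazolidin-2-one | O=C1N[C@@H](Cc2ccccc2)CO1 | starting material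
10 | [5-bromo-2-(methoxymethoxy)-3-(triisopropylsilyloxy)phenyl]acetic pivalic anhydride | COCOc1c(CC(=O)OC(=O)C(C)(C)C)cc(Br)cc1O[Si](C(C)C)(C(C)C)C(C)C | intermediate (not isolated)
11 | (S)-4-benzyl-3-{[5-bromo-2-(methoxymethoxy)-3-(triisopropylsilyloxy)phenyl]acetyl}oxazolidin-2-one | COCOc1c(CC(=O)N2[C@@H](Cc3ccccc3)COC2=O)cc(Br)cc1O[Si](C(C)C)(C(C)C)C(C)C | intermediate
12 | 3,4-dihydroxybenzaldehyde | O=Cc1ccc(O)c(O)c1 | starting material
13 | 3-hydroxy-4-(methoxymethoxy)benzaldehyde | COCOc1ccc(C=O)cc1O | intermediate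
14 | 4-(methoxymethoxy)-3-(triisopropylsilyloxy)benzaldehyde | COCOc1ccc(C=O)cc1O[Si](C(C)C)(C(C)C)C(C)C | intermediate
15 | [4-(methoxymethoxy)-3-(triisopropylsilyloxy)phenyl]methanol | COCOc1ccc(CO)cc1O[Si](C(C)C)(C(C)C)C(C)C | intermediate
16 | 4-(bromomethyl)-1-(methoxymethoxy)-2-(triisopropylsilyloxy)benzene | COCOc1ccc(CBr)cc1O[Si](C(C)C)(C(C)C)C(C)C | intermediate
17 | sodium (Z)-enolate of 11 | COCOc1c(/C=C(\[O-])N2[C@@H](Cc3ccccc3)COC2=O)cc(Br)cc1O[Si](C(C)C)(C(C)C)C(C)C.[Na+] | intermediate (not isolated)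
18 | (S)-4-benzyl-3-{(2S)-2-[5-bromo-2-(methoxymethoxy)-3-(triisopropylsilyloxy)phenyl]-3-[4-(methoxymethoxy)-3-(triisopropylsilyloxy)phenyl]propanoyl}oxazolidin-2-one | Brc1cc(O[Si](C(C)C)(C(C)C)C(C)C)c(OCOC)c(c1)[C@@H](C(=O)N2[C@@H](Cc3ccccc3)COC2=O)Cc4ccc(OCOC)c(O[Si](C(C)C)(C(C)C)C(C)C)c4 | intermediate
19 | (2S)-2-[5-bromo-2-(methoxymethoxy)-3-(triisopropylsilyloxy)phenyl]-3-[4-(methoxymethoxy)-3-(triisopropylsilyloxy)phenyl]propanoic acid | Brc1cc(O[Si](C(C)C)(C(C)C)C(C)C)c(OCOC)c(c1)[C@@H](C(=O)O)Cc2ccc(OCOC)c(O[Si](C(C)C)(C(C)C)C(C)C)c2 | intermediate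
20 | methyl (2S)-2-[5-bromo-2-(methoxymethoxy)-3-(triisopropylsilyloxy)phenyl]-3-[4-(methoxymethoxy)-3-(triisopropylsilyloxy)phenyl]propanoate | Brc1cc(O[Si](C(C)C)(C(C)C)C(C)C)c(OCOC)c(c1)[C@@H](C(=O)OC)Cc2ccc(OCOC)c(O[Si](C(C)C)(C(C)C)C(C)C)c2 | intermediate
21 | methyl acrylate | COC(=O)C=C | starting material
22 | methyl (2S)-2-{5-[(E)-3-methoxy-3-oxoprop-1-enyl]-2-(methoxymethoxy)-3-(triisopropylsilyloxy)phenyl}-3-[4-(methoxymethoxy)-3-(triisopropylsilyloxy)phenyl]propanoate | COC(=O)/C=C/c1cc(O[Si](C(C)C)(C(C)C)C(C)C)c(OCOC)c(c1)[C@@H](C(=O)OC)Cc2ccc(OCOC)c(O[Si](C(C)C)(C(C)C)C(C)C)c2 | intermediate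
23 | methyl (2S)-2-{2-hydroxy-5-[(E)-3-methoxy-3-oxoprop-1-enyl]-3-(triisopropylsilyloxy)phenyl}-3-[4-hydroxy-3-(triisopropylsilyloxy)phenyl]propanoate | COC(=O)/C=C/c1cc(O[Si](C(C)C)(C(C)C)C(C)C)c(O)c(c1)[C@@H](C(=O)OC)Cc2ccc(O)c(O[Si](C(C)C)(C(C)C)C(C)C)c2 | intermediate (key-step precursor)
24 | methyl (2S)-2-{2-hydroxy-5-[(E)-3-methoxy-3-oxoprop-1-enyl]-3-(triisopropylsilyloxy)phenyl}-3-[4-oxo-3-(triisopropylsilyloxy)cyclohexa-2,5-dien-1-ylidene]propanoate | COC(=O)/C=C/c1cc(O[Si](C(C)C)(C(C)C)C(C)C)c(O)c(c1)[C@@H](C(=O)OC)C=C2C=CC(=O)C(O[Si](C(C)C)(C(C)C)C(C)C)=C2 | intermediate (not isolated)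
25 | methyl (2R,3R)-2-[4-hydroxy-3-(triisopropylsilyloxy)phenyl]-5-[(E)-3-methoxy-3-oxoprop-1-enyl]-7-(triisopropylsilyloxy)-2,3-dihydro-1-benzofuran-3-carboxylate | COC(=O)/C=C/c1cc(O[Si](C(C)C)(C(C)C)C(C)C)c2c(c1)[C@@H](C(=O)OC)[C@H](c3ccc(O)c(O[Si](C(C)C)(C(C)C)C(C)C)c3)O2 | intermediate (key-step product)
26 | methyl (2R,3R)-2-(3,4-dihydroxyphenyl)-7-hydroxy-5-[(E)-3-methoxy-3-oxoprop-1-enyl]-2,3-dihydro-1-benzofuran-3-carboxylate | COC(=O)/C=C/c1cc(O)c2c(c1)[C@@H](C(=O)OC)[C@H](c1ccc(O)c(O)c1)O2 | target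

**Step count**

Total steps: 18. Longest linear sequence: 14 steps (steps 1–7 and 12–18, from compound 1).

**Steps most likely to fail, with fallbacks**

Step 17. The oxidation may start at the cinnamate-bearing ring-A phenol instead of ring B. The quinone methide may tautomerise to the stilbene with loss of the C3 centre, or the product may be dehydrogenated further to the benzofuran. The fallback reaches the same quinone methide by ionisation instead of oxidation; it sets out from acid 8 and aldehyde 14 and comes back at 25. Acid 8 is coupled as in step 7 with (R)-4-benzyloxazolidin-2-one to give (R)-4-benzyl-3-{[5-bromo-2-(methoxymethoxy)-3-(triisopropylsilyloxy)phenyl]acetyl}oxazolidin-2-one F1. The antipodal auxiliary is needed because the boron aldol uses the enolate face opposite to the one used in the sodium enolate alkylation. An Evans syn-aldol reaction (Bu2BOTf, i-Pr2NEt, CH2Cl2, −78 to 0 °C, then 14) should give (R)-4-benzyl-3-{(2R,3R)-2-[5-bromo-2-(methoxymethoxy)-3-(triisopropylsilyloxy)phenyl]-3-hydroxy-3-[4-(methoxymethoxy)-3-(triisopropylsilyloxy)phenyl]propanoyl}oxazolidin-2-one F2. LiOOH cleavage as in step 13 gives (2R,3R)-2-[5-bromo-2-(methoxymethoxy)-3-(triisopropylsilyloxy)phenyl]-3-hydroxy-3-[4-(methoxymethoxy)-3-(triisopropylsilyloxy)phenyl]propanoic acid F3. TMSCHN2 then gives methyl (2R,3R)-2-[5-bromo-2-(methoxymethoxy)-3-(triisopropylsilyloxy)phenyl]-3-hydroxy-3-[4-(methoxymethoxy)-3-(triisopropylsilyloxy)phenyl]propanoate F4. Heck coupling with 21 as in step 15 gives methyl (2R,3R)-3-hydroxy-2-{5-[(E)-3-methoxy-3-oxoprop-1-enyl]-2-(methoxymethoxy)-3-(triisopropylsilyloxy)phenyl}-3-[4-(methoxymethoxy)-3-(triisopropylsilyloxy)phenyl]propanoate F5. Methanolic HCl then removes both MOM groups and ionises the 4-hydroxybenzylic alcohol to methide 24, which closes to 25 as in the main route.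

Step 12. The hindered ortho-disubstituted arylacetyl enolate may alkylate slowly, the enolate may lose the auxiliary as a ketene on warming, or the electron-rich benzyl bromide may decompose before it reacts. The fallback replaces enolate alkylation by condensation and hydrogenation; it sets out from acid 8 and aldehyde 14 and comes back at 19. A Perkin–Oglialoro condensation (Ac2O, Et3N, about 100 °C) should give (E)-2-[5-bromo-2-(methoxymethoxy)-3-(triisopropylsilyloxy)phenyl]-3-[4-(methoxymethoxy)-3-(triisopropylsilyloxy)phenyl]prop-2-enoic acid F6. Asymmetric hydrogenation of this 2,3-diarylacrylic acid (Rh(I) with a chiral ferrocenyl bisphosphine, or a Ru(OAc)2/BINAP-type catalyst, H2, MeOH, Et3N) would then give 19; the sense of induction cannot be predicted with confidence here, so the ligand antipode that delivers the (S)-acid would have to be found by screening.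

Step 13. Hydroxide may attack an aryl silyl ether or the ring carbonyl of the hindered imide, or cleavage may be too slow at 0 °C. The fallback removes the auxiliary by reduction and restores the acid by oxidation; it sets out from 18 and comes back at 19. LiBH4 (THF, a little MeOH, 0 °C) should give (2S)-2-[5-bromo-2-(methoxymethoxy)-3-(triisopropylsilyloxy)phenyl]-3-[4-(methoxymethoxy)-3-(triisopropylsilyloxy)phenyl]propan-1-ol F7 together with the recovered auxiliary. TEMPO/PhI(OAc)2 in aqueous acetonitrile, as in step 6, then oxidises F7 to 19; the time spent at the α-aryl aldehyde stage is kept short to protect the stereocentre.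

**Further compounds**

F1 | step 17 | (R)-4-benzyl-3-{[5-bromo-2-(methoxymethoxy)-3-(triisopropylsilyloxy)phenyl]acetyl}oxazolidin-2-one | COCOc1c(CC(=O)N2[C@H](Cc3ccccc3)COC2=O)cc(Br)cc1O[Si](C(C)C)(C(C)C)C(C)C
F2 | step 17 | (R)-4-benzyl-3-{(2R,3R)-2-[5-bromo-2-(methoxymethoxy)-3-(triisopropylsilyloxy)phenyl]-3-hydroxy-3-[4-(methoxymethoxy)-3-(triisopropylsilyloxy)phenyl]propanoyl}oxazolidin-2-one | Brc1cc(O[Si](C(C)C)(C(C)C)C(C)C)c(OCOC)c(c1)[C@@H](C(=O)N2[C@H](Cc3ccccc3)COC2=O)[C@@H](O)c4ccc(OCOC)c(O[Si](C(C)C)(C(C)C)C(C)C)c4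
F3 | step 17 | (2R,3R)-2-[5-bromo-2-(methoxymethoxy)-3-(triisopropylsilyloxy)phenyl]-3-hydroxy-3-[4-(methoxymethoxy)-3-(triisopropylsilyloxy)phenyl]propanoic acid | Brc1cc(O[Si](C(C)C)(C(C)C)C(C)C)c(OCOC)c(c1)[C@@H](C(=O)O)[C@@H](O)c2ccc(OCOC)c(O[Si](C(C)C)(C(C)C)C(C)C)c2
F4 | step 17 | methyl (2R,3R)-2-[5-bromo-2-(methoxymethoxy)-3-(triisopropylsilyloxy)phenyl]-3-hydroxy-3-[4-(methoxymethoxy)-3-(triisopropylsilyloxy)phenyl]propanoate | Brc1cc(O[Si](C(C)C)(C(C)C)C(C)C)c(OCOC)c(c1)[C@@H](C(=O)OC)[C@@H](O)c2ccc(OCOC)c(O[Si](C(C)C)(C(C)C)C(C)C)c2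
F5 | step 17 | methyl (2R,3R)-3-hydroxy-2-{5-[(E)-3-methoxy-3-oxoprop-1-enyl]-2-(methoxymethoxy)-3-(triisopropylsilyloxy)phenyl}-3-[4-(methoxymethoxy)-3-(triisopropylsilyloxy)phenyl]propanoate | COC(=O)/C=C/c1cc(O[Si](C(C)C)(C(C)C)C(C)C)c(OCOC)c(c1)[C@@H](C(=O)OC)[C@@H](O)c2ccc(OCOC)c(O[Si](C(C)C)(C(C)C)C(C)C)c2
F6 | step 12 | (E)-2-[5-bromo-2-(methoxymethoxy)-3-(triisopropylsilyloxy)phenyl]-3-[4-(methoxymethoxy)-3-(triisopropylsilyloxy)phenyl]prop-2-enoic acid | OC(=O)/C(=C/c1ccc(OCOC)c(O[Si](C(C)C)(C(C)C)C(C)C)c1)c1cc(Br)cc(O[Si](C(C)C)(C(C)C)C(C)C)c1OCOC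
F7 | step 13 | (2S)-2-[5-bromo-2-(methoxymethoxy)-3-(triisopropylsilyloxy)phenyl]-3-[4-(methoxymethoxy)-3-(triisopropylsilyloxy)phenyl]propan-1-ol | Brc1cc(O[Si](C(C)C)(C(C)C)C(C)C)c(OCOC)c(c1)[C@@H](CO)Cc2ccc(OCOC)c(O[Si](C(C)C)(C(C)C)C(C)C)c2
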